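## Retrosynthetic overview

- The strategy rests on the aryl ether at C11. Its oxygen sits on C7 of a coumarin whose benzene ring (C4a, C5, C6, C7, C8, C8a) carries oxygen at C7 and C8a in a 1,3-relation, the pattern a vinylketene/alkoxyacetylene benzannulation delivers.
- Target ⇒ triol (C15 angelate installed last) ⇒ protected 7-alkoxycoumarin ⇒ (E)-2-hydroxy-4-alkoxycinnamate (pyranone ring by E→Z isomerisation and lactonisation).
- Key disconnection: benzene ring ⇒ C11 ethynyl ether 15 + dienyl diazoketone 21 (photo-Wolff shift, [2+2], 4π opening, 6π closure). The hindered C11–O–C bond is made at an sp carbon from trichloroethylene, not by substitution at C11.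
- Decalin 10 ⇒ epoxy alcohol 4 by SnCl4 epoxy-polyene cyclisation, then C8 carbinol by epoxidation/hydride; 4 ⇒ farnesol (benzyl ether, SeO2, Sharpless epoxidation).
- Ring order: rings A and B together (step 4), benzene ring (step 13), pyranone ring (step 14).

Key step: step 13

## Remarks on the chemistry (assumptions)

- Locants: C1–C10 are the decalin carbons, C11 the CH2 on C9, C12 the methyl on C8, C15 the oxygenated CH2 on C4. Open-chain compounds use farnesol locants. With these locants the target is (3R,4S,5S,8S,9R,10R).
- Ring configuration: 3-OH, the C4 methyl, the C10 methyl and C11 lie on one face; C15, H5, H9 and the 8-OH lie on the other.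
- The C8 hydroxyl is carried as a methoxymethyl ether. A silyl group on O8 could migrate to the C11 alkoxide (six-membered transfer) under the KH of step 10.
- The diene ester is carried as the ethyl ester (lost as ethanol in step 14), because ethyl (E)-4-oxobut-2-enoate is the readily bought aldehyde.
- The diazoketone is made by diazo transfer, because diazomethane would add across so electron-poor a diene.

## Route

Step 1
Reactants: 1 (2E,6E)-farnesol
Product: 2 (2E,6E)-farnesyl benzyl ether
Conditions: NaH, BnBr, Bu4NI (cat.), THF, 0 °C to rt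
Reagents that add atoms: benzyl bromide, BrCc1ccccc1
Why: Williamson ether synthesis; the benzyl group masks the future C11 oxygen through the Lewis-acid, peracid, hydride and acetalisation steps and leaves later by hydrogenolysis.

Step 2
Reactants: 2 (2E,6E)-farnesyl benzyl ether
Product: 3 (2E,6E,10E)-12-(benzyloxy)-2,6,10-trimethyldodeca-2,6,10-trien-1-ol
Conditions: SeO2 (cat.), t-BuOOH, salicylic acid (cat.), CH2Cl2, 0 °C to rt
Reagents that add atoms: selenium dioxide (oxygen carrier), O=[Se]=O; tert-butyl hydroperoxide, CC(C)(C)OO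
Why: Sharpless catalytic SeO2 allylic oxidation (ene reaction, then [2,3]-shift) attacks the terminal, most electron-rich trisubstituted alkene at its E-methyl group, which should give the E-allylic alcohol and mark the carbon that becomes C15.

Step 3
Reactants: 3 (2E,6E,10E)-12-(benzyloxy)-2,6,10-trimethyldodeca-2,6,10-trien-1-ol
Product: 4 (10R,11R)-10,11-epoxy-12-hydroxyfarnesyl benzyl ether
Conditions: Ti(OiPr)4 (10 mol %), D-(−)-diethyl tartrate (12 mol %), t-BuOOH, 4 Å MS, CH2Cl2, −20 °C
Reagents that add atoms: tert-butyl hydroperoxide, CC(C)(C)OO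
Why: Sharpless asymmetric epoxidation touches only the allylic-alcohol alkene, and the D-(−)-tartrate ligand should deliver oxygen to the face that gives the (2R,3R)-epoxy alcohol (the L-(+) ester gives the (2S,3S) series with E-allylic alcohols), which fixes C3 directly and C4 through the E geometry.

Step 4
Reactants: 4 (10R,11R)-10,11-epoxy-12-hydroxyfarnesyl benzyl ether
Product: 5 11-benzyloxydrim-7-ene-3,15-diol
Conditions: SnCl4, CH2Cl2, −78 °C; aq NaHCO3
Reagents that add atoms: none
Why: Lewis-acid epoxy-polyene (Stork–Eschenmoser) bicyclisation: the C6=C7 alkene opens the tin-bound oxirane at its tertiary carbon with inversion while the C2=C3 alkene closes ring B through a chair–chair array, so C3 is retained, the E-CH2OH becomes the equatorial C15 at C4, anti addition across the two E-alkenes sets the trans ring fusion (C5, C10) and the equatorial C9 side chain, and loss of H7 should give mainly the Δ7 alkene (any Δ8(12) isomer reaches 8 by the same two operations).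

Step 5
Reactants: 5 11-benzyloxydrim-7-ene-3,15-diol
Product: 6 11-benzyloxy-3,15-O-isopropylidenedrim-7-ene-3,15-diol
Conditions: Me2C(OMe)2, PPTS (cat.), CH2Cl2, rt
Reagents that add atoms: 2,2-dimethoxypropane, COC(C)(C)OC
Why: acid-catalysed transacetalisation; the equatorial 3-OH and the equatorial C15 hydroxymethyl group form a strain-free 1,3-dioxane, as in 3,23-diols of the hederagenin type.

Step 6
Reactants: 6 11-benzyloxy-3,15-O-isopropylidenedrim-7-ene-3,15-diol
Product: 7 11-benzyloxy-7,8-epoxy-3,15-O-isopropylidenedrimane-3,15-diol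
Conditions: mCPBA, NaHCO3, CH2Cl2, 0 °C
Reagents that add atoms: 3-chloroperoxybenzoic acid, OOC(=O)c1cccc(Cl)c1
Why: Prilezhaev epoxidation; the peracid should approach the Δ7 alkene from the face opposite the axial C10 methyl group, which places the oxirane oxygen on the side of H5 and H9 and so sets the C8 configuration.

Step 7
Reactants: 7 11-benzyloxy-7,8-epoxy-3,15-O-isopropylidenedrimane-3,15-diol
Product: 8 11-benzyloxy-3,15-O-isopropylidenedrimane-3,8,15-triol (8-OH free)
Conditions: LiAlH4, THF, 65 °C
Reagents that add atoms: none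
Why: hydride opens the trisubstituted oxirane by SN2 attack at the secondary C7, so the C8–O bond and its configuration are untouched and the tertiary carbinol results, as in the classical conversion of labd-7-ene oxides into 8-hydroxylabdanes.

Step 8
Reactants: 8 11-benzyloxy-3,15-O-isopropylidenedrimane-3,8,15-triol
Product: 9 11-benzyloxy-3,15-O-isopropylidene-8-O-methoxymethyldrimane-3,8,15-triol
Conditions: MOMCl, i-Pr2NEt, Bu4NI (cat.), ClCH2CH2Cl, 60 °C
Reagents that add atoms: chloromethyl methyl ether, COCCl
Why: alkylation of the tertiary alcohol by the reactive α-chloro ether under amine buffering; an acetal ether is stable to KH, n-BuLi, ketenes and light and cannot migrate to the neighbouring C11 oxygen.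

Step 9
Reactants: 9 11-benzyloxy-3,15-O-isopropylidene-8-O-methoxymethyldrimane-3,8,15-triol
Product: 10 3,15-O-isopropylidene-8-O-methoxymethyldrimane-3,8,11,15-tetrol (11-OH free)
Conditions: H2 (1 atm), Pd/C, EtOAc, rt
Reagents that add atoms: none
Why: hydrogenolysis of the benzyl ether; both acetals are inert under neutral hydrogenation and the molecule holds no alkene at this stage.

Step 10
Reactants: 10 3,15-O-isopropylidene-8-O-methoxymethyldrimane-3,8,11,15-tetrol; 11 trichloroethylene
Product: 15 11-O-ethynyl-3,15-O-isopropylidene-8-O-methoxymethyldrimane-3,8,11,15-tetrol, via dichlorovinyl ether 12 (not isolated), via chloroethynyl ether 13 (not isolated), via lithium acetylide 14 (not isolated)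
Conditions: KH, THF, 0 °C; Cl2C=CHCl, rt; then n-BuLi, −78 to −40 °C; H2O, −78 °C
Reagents that add atoms: none
Why: Greene ynol ether synthesis: the potassium alkoxide adds to dichloroacetylene formed in situ from trichloroethylene, and n-BuLi then effects β-elimination and Cl/Li exchange before protonation, so the hindered C11–O–C bond is made by addition–elimination at an unsaturated carbon and not by substitution at the neopentyl-like C11.

Step 11
Reactants: 16 ethyl (E)-4-oxobut-2-enoate; 17 1-(triphenylphosphoranylidene)propan-2-one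
Product: 18 ethyl (2E,4E)-6-oxohepta-2,4-dienoate
Conditions: CH2Cl2, rt
Reagents that add atoms: none
Why: Wittig olefination with a ketone-stabilised ylide, which reacts only at the aldehyde and should give the E alkene.

Step 12
Reactants: 18 ethyl (2E,4E)-6-oxohepta-2,4-dienoate
Product: 21 ethyl (2E,4E)-7-diazo-6-oxohepta-2,4-dienoate, via lithium enolate 19 (not isolated), via trifluoroacetyl diketone 20 (not isolated)
Conditions: LiN(SiMe3)2, THF, −78 °C; CF3CO2CH2CF3, −78 °C; aq HCl work-up; then MsN3, Et3N, H2O, MeCN, rt
Reagents that add atoms: methanesulfonyl azide, CS(=O)(=O)N=[N+]=[N-]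
Why: Danheiser detrifluoroacetylative diazo transfer: the methyl group is the only enolisable position, Claisen trifluoroacetylation activates it, and Regitz-type transfer from the sulfonyl azide expels the trifluoroacetyl group as the N-acylsulfonamide.

Step 13
Reactants: 15 11-O-ethynyl-3,15-O-isopropylidene-8-O-methoxymethyldrimane-3,8,11,15-tetrol; 21 ethyl (2E,4E)-7-diazo-6-oxohepta-2,4-dienoate
Product: 26 ethyl (E)-3-[2-hydroxy-4-(protected driman-11-yloxy)phenyl]prop-2-enoate, via dienylketene 22 (not isolated), via cyclobutenone 23 (not isolated), via ring-opened ketene 24 (not isolated), via cyclohexadienone 25 (not isolated)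
Conditions: hν (365 nm), ClCH2CH2Cl, 20 °C, slow addition of 21; then 80 °C
Reagents that add atoms: none
Why: Irradiation expels N2 from 21 and the dienyl group shifts from the acyl carbon to the carbene carbon (photo-Wolff), which gives dienylketene 22 and the future C5–C6 bond; the ketene carbonyl carbon then bonds to the nucleophilic CH terminus of ynol ether 15 (C8–C8a) and the ketene α-carbon to the alkoxy carbon (C6–C7) in a regiospecific [2+2] cycloaddition to cyclobutenone 23. Conrotatory 4π opening of 23 gives ketene 24 with the dienyl arm cis to the ketene, and thermal disrotatory 6π electrocyclisation onto the first alkene of that arm forms C4a–C8a and closes the six-membered carbocycle, which tautomerises (25 to 26) to the phenol. The closest known reaction is the Danheiser benzannulation of vinylketenes, generated from α-diazo enones, with alkoxyacetylenes to resorcinol monoethers. No stereocentre is created, and the (E)-acrylate geometry is carried over from the remote alkene of 21. The step needs regioselectivity (ether oxygen meta to the phenol oxygen and para to the acrylate carbon), which the ketene/ynol ether polarity secures, and chemoselectivity, which the aprotic acetal groups and the two-stage protocol (ketene consumed at 20 °C before the phenol appears at 80 °C) secure. The main hazard is E-to-Z isomerisation of the central alkene of 22, which would let it close on itself to an ethyl salicylate, so long-wavelength light absorbed by the diazoketone and a low stationary concentration of 21 are used.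

Step 14
Reactants: 26 ethyl (E)-3-[2-hydroxy-4-(protected driman-11-yloxy)phenyl]prop-2-enoate
Product: 28 7-(3,15-O-isopropylidene-8-O-methoxymethyl-3,8,15-trihydroxydriman-11-yloxy)-2H-chromen-2-one, via Z-cinnamate 27 (not isolated)
Conditions: hν (365 nm), MeCN (dilute, degassed), rt
Reagents that add atoms: none
Why: direct excitation turns the (E)-2-hydroxycinnamate into its Z isomer, whose phenol oxygen lies next to the ester carbonyl and lactonises with loss of ethanol to the pyranone ring (the reaction by which o-hydroxycinnamate photocages release alcohols), while high dilution limits coumarin [2+2] photodimerisation.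

Step 15
Reactants: 28 7-(3,15-O-isopropylidene-8-O-methoxymethyl-3,8,15-trihydroxydriman-11-yloxy)-2H-chromen-2-one
Product: 29 7-(3,8,15-trihydroxydriman-11-yloxy)-2H-chromen-2-one
Conditions: HCl (3 M aq), THF/MeOH, 45 °C
Reagents that add atoms: none
Why: acid hydrolysis of both acetals; the isopropylidene ketal releases the 3,15-diol and the methoxymethyl ether fragments at its acetal carbon, not at the tertiary C8–O bond, while the lactone and the aryl alkyl ether are stable to aqueous acid.

Step 16
Reactants: 29 7-(3,8,15-trihydroxydriman-11-yloxy)-2H-chromen-2-one; 30 angelic acid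
Product: 31 CNP0139045.1
Conditions: 30, 2,4,6-Cl3C6H2COCl, Et3N, toluene, rt; then 29, toluene, 70 °C
Reagents that add atoms: none
Why: Yamaguchi esterification; the bulky mixed anhydride should acylate the primary C15 hydroxyl faster than the secondary C3 hydroxyl flanked by the quaternary C4 (as in 23-O-acylation of hederagenin-type diols) and not the tertiary C8 hydroxyl, and the absence of a nucleophilic catalyst keeps the Z alkene of the angelate.

## Compound list

1 | (2E,6E)-farnesol | CC(C)=CCC/C(C)=C/CC/C(C)=C/CO | starting material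
2 | (2E,6E)-farnesyl benzyl ether | CC(C)=CCC/C(C)=C/CC/C(C)=C/COCc1ccccc1 | intermediate
3 | (2E,6E,10E)-12-(benzyloxy)-2,6,10-trimethyldodeca-2,6,10-trien-1-ol | OC/C(C)=C/CC/C(C)=C/CC/C(C)=C/COCc1ccccc1 | intermediate
4 | [(2R,3R)-3-[(3E,7E)-9-(benzyloxy)-3,7-dimethylnona-3,7-dien-1-yl]-2-methyloxiran-2-yl]methanol, the (10R,11R)-epoxy alcohol | OC[C@@]1(C)O[C@@H]1CC/C(C)=C/CC/C(C)=C/COCc1ccccc1 | intermediate
5 | 11-benzyloxydrim-7-ene-3,15-diol, trans-decalin with ring configuration as in 31 | OC[C@]1(C)[C@H]2CC=C(C)[C@@H](COCc3ccccc3)[C@]2(C)CC[C@H]1O | intermediate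
6 | 3,15-O-isopropylidene acetal of 5 | CC1(C)OC[C@]2(C)[C@H]3CC=C(C)[C@@H](COCc4ccccc4)[C@]3(C)CC[C@H]2O1 | intermediate
7 | 7,8-epoxide of 6, oxirane oxygen on the face opposite the C10 methyl | CC1(C)OC[C@]2(C)[C@H]3C[C@@H]4O[C@]4(C)[C@@H](COCc5ccccc5)[C@]3(C)CC[C@H]2O1 | intermediate
8 | 11-benzyloxy-3,15-O-isopropylidenedrimane-3,8,15-triol, tertiary 8-OH trans to the C10 methyl | CC1(C)OC[C@]2(C)[C@H]3CC[C@](C)(O)[C@@H](COCc4ccccc4)[C@]3(C)CC[C@H]2O1 | intermediate
9 | 8-O-methoxymethyl ether of 8 | CC1(C)OC[C@]2(C)[C@H]3CC[C@](C)(OCOC)[C@@H](COCc4ccccc4)[C@]3(C)CC[C@H]2O1 | intermediate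
10 | 3,15-O-isopropylidene-8-O-methoxymethyldrimane-3,8,11,15-tetrol, 11-OH free | CC1(C)OC[C@]2(C)[C@H]3CC[C@](C)(OCOC)[C@@H](CO)[C@]3(C)CC[C@H]2O1 | intermediate
11 | trichloroethylene | ClC=C(Cl)Cl | starting material
12 | (E)-1,2-dichlorovinyl ether of 10 at O11 | CC1(C)OC[C@]2(C)[C@H]3CC[C@](C)(OCOC)[C@@H](CO/C(Cl)=C\Cl)[C@]3(C)CC[C@H]2O1 | intermediate
13 | chloroethynyl ether of 10 at O11 | CC1(C)OC[C@]2(C)[C@H]3CC[C@](C)(OCOC)[C@@H](COC#CCl)[C@]3(C)CC[C@H]2O1 | intermediate
14 | lithium acetylide of the O11 ethynyl ether | CC1(C)OC[C@]2(C)[C@H]3CC[C@](C)(OCOC)[C@@H](COC#C[Li])[C@]3(C)CC[C@H]2O1 | intermediate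
15 | C11 ethynyl ether of the protected decalin core | CC1(C)OC[C@]2(C)[C@H]3CC[C@](C)(OCOC)[C@@H](COC#C)[C@]3(C)CC[C@H]2O1 | intermediate
16 | ethyl (E)-4-oxobut-2-enoate | CCOC(=O)/C=C/C=O | starting material
17 | 1-(triphenylphosphoranylidene)propan-2-one | CC(=O)C=P(c1ccccc1)(c1ccccc1)c1ccccc1 | starting material
18 | ethyl (2E,4E)-6-oxohepta-2,4-dienoate | CCOC(=O)/C=C/C=C/C(C)=O | intermediate
19 | lithium enolate of 18 at the methyl ketone | [Li+].[O-]C(=C)/C=C/C=C/C(=O)OCC | intermediate
20 | ethyl (2E,4E)-8,8,8-trifluoro-6,8-dioxoocta-2,4-dienoate | CCOC(=O)/C=C/C=C/C(=O)CC(=O)C(F)(F)F | intermediate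
21 | ethyl (2E,4E)-7-diazo-6-oxohepta-2,4-dienoate | CCOC(=O)/C=C/C=C/C(=O)C=[N+]=[N-] | intermediate
22 | ethyl (2E,4E)-7-oxohepta-2,4,6-trienoate (dienylketene) | CCOC(=O)/C=C/C=C/C=C=O | intermediate
23 | 3-(protected driman-11-yloxy)-4-[(1E,3E)-4-ethoxycarbonylbuta-1,3-dienyl]cyclobut-2-en-1-one, either configuration at C4 of the four-membered ring | CC1(C)OC[C@]2(C)[C@H]3CC[C@](C)(OCOC)[C@@H](COC4=CC(=O)C4/C=C/C=C/C(=O)OCC)[C@]3(C)CC[C@H]2O1 | intermediate
24 | ring-opened ketene, ethyl 7-(protected driman-11-yloxy)-9-oxonona-2,4,6,8-tetraenoate with ketene and dienyl arm cis | CC1(C)OC[C@]2(C)[C@H]3CC[C@](C)(OCOC)[C@@H](COC(/C=C=O)=C/C=C/C=C/C(=O)OCC)[C@]3(C)CC[C@H]2O1 | intermediate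
25 | 3-(protected driman-11-yloxy)-6-[(E)-2-ethoxycarbonylvinyl]cyclohexa-2,4-dien-1-one | CC1(C)OC[C@]2(C)[C@H]3CC[C@](C)(OCOC)[C@@H](COC4=CC(=O)C(/C=C/C(=O)OCC)C=C4)[C@]3(C)CC[C@H]2O1 | intermediate
26 | ethyl (E)-3-[2-hydroxy-4-(3,15-O-isopropylidene-8-O-methoxymethyl-3,8,15-trihydroxydriman-11-yloxy)phenyl]prop-2-enoate | CC1(C)OC[C@]2(C)[C@H]3CC[C@](C)(OCOC)[C@@H](COc4cc(O)c(/C=C/C(=O)OCC)cc4)[C@]3(C)CC[C@H]2O1 | intermediate
27 | (Z) isomer of 26 | CC1(C)OC[C@]2(C)[C@H]3CC[C@](C)(OCOC)[C@@H](COc4cc(O)c(/C=C\C(=O)OCC)cc4)[C@]3(C)CC[C@H]2O1 | intermediate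
28 | 7-(3,15-O-isopropylidene-8-O-methoxymethyl-3,8,15-trihydroxydriman-11-yloxy)-2H-chromen-2-one | CC1(C)OC[C@]2(C)[C@H]3CC[C@](C)(OCOC)[C@@H](COc4ccc5ccc(=O)oc5c4)[C@]3(C)CC[C@H]2O1 | intermediate
29 | 7-(3,8,15-trihydroxydriman-11-yloxy)-2H-chromen-2-one | OC[C@]1(C)[C@H]2CC[C@](C)(O)[C@@H](COc3ccc4ccc(=O)oc4c3)[C@]2(C)CC[C@H]1O | intermediate
30 | angelic acid, (Z)-2-methylbut-2-enoic acid | C/C=C(/C)C(=O)O | starting material
31 | CNP0139045.1, (3R,4S,5S,8S,9R,10R)-3,8-dihydroxy-11-(2-oxo-2H-chromen-7-yloxy)driman-15-yl (Z)-2-methylbut-2-enoate | C/C=C(/C)C(=O)OC[C@]1(C)[C@H]2CC[C@](C)(O)[C@@H](COc3ccc4ccc(=O)oc4c3)[C@]2(C)CC[C@H]1O | target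

## Step count and risk

Total step count: 16. Longest linear sequence: 14 steps (steps 1–10 and 13–16); steps 11 and 12 form the short diazoketone branch.

Steps most likely to fail:

- **Step 13 (key benzannulation).** Photoisomerisation of the diene arm of the diazoketone or of ketene 22 could lead to self-closure of the ketene, ketene oligomerisation could outrun the [2+2] capture, and the ynol ether could fragment thermally by a retro-ene path before it is consumed. Fallback: the aryl ether is made without building the ring. Alcohol 10 is coupled with commercial 7-bromocoumarin by Pd-catalysed C–O cross-coupling ([Pd(allyl)Cl]2, RockPhos, Cs2CO3, toluene, 90 °C). The C–O bond then forms by reductive elimination at the aryl carbon, so C11 is still not a substitution centre, and the product is coumarin 28, where the route is rejoined. No new compound is made on the way (F0: none).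

- **Step 4 (epoxy-polyene cyclisation).** The hydroxymethyl group slows ionisation at the tertiary oxirane carbon, so hydride shift to a carbonyl compound, arrest after ring A, or scrambling of the terminating elimination may compete. Fallback: epoxy alcohol 4 is cyclised in the radical manifold. Cp2TiCl (from Cp2TiCl2 and Mn dust, THF, rt) opens the oxirane homolytically at the tertiary carbon, and the cascade ends by β-hydride loss to the exocyclic alkene diol F1. Acetalisation (2,2-dimethoxypropane, PPTS) gives acetonide F2, mCPBA gives spiro-oxirane F3 from the face opposite the C10 methyl, and LiAlH4 (hydride to the oxirane CH2) returns to carbinol 8. In this manifold C4 is set by the chair transition state (larger CH2O group equatorial) and not by stereospecific opening, so its configuration would have to be confirmed by NOE before going on.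

- **Step 16 (selective angeloylation).** Acylation may spread to the C3 hydroxyl, and the acyl donor may isomerise Z to E (tiglate). Fallback: triol 29 is first converted with Bu2SnO (toluene, reflux, water removed) into the 3,15-O-dibutylstannylene acetal F4. This is acylated at the primary oxygen by angelic anhydride at 0 °C without base or nucleophilic catalyst, and gives target 31 directly.

## Further compounds

F0 | step 13 | none | none
F1 | step 4 | 11-benzyloxydrim-8(12)-ene-3,15-diol | OC[C@]1(C)[C@H]2CCC(=C)[C@@H](COCc3ccccc3)[C@]2(C)CC[C@H]1O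
F2 | step 4 | 3,15-O-isopropylidene acetal of F1 | CC1(C)OC[C@]2(C)[C@H]3CCC(=C)[C@@H](COCc4ccccc4)[C@]3(C)CC[C@H]2O1
F3 | step 4 | 8,12-epoxide of F2, oxirane oxygen on the face opposite the C10 methyl | CC1(C)OC[C@]2(C)[C@H]3CC[C@]4(OC4)[C@@H](COCc5ccccc5)[C@]3(C)CC[C@H]2O1
F4 | step 16 | 3,15-O-dibutylstannylene acetal of 29 | CCCC[Sn]1(CCCC)OC[C@]2(C)[C@H]3CC[C@](C)(O)[C@@H](COc4ccc5ccc(=O)oc5c4)[C@]3(C)CC[C@H]2O1
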